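**Remark on the chemistry (numbering and tautomers).** Caryophyllane numbering is used: C1 and C9 are the cyclobutane CH carbons, C4 the O‑bearing quaternary carbon, C5 its CH neighbour, C8 the methylidene carbon, C10/C11 the CH2/CMe2 of ring A, C1' the CH2 between C5 and ring D. Ring D is numbered C2' (on C1'), C3' (ether carbon), C4' (CMe2), C5' (ketone), C6' (acyl‑bearing), C7' (enol carbon). Ring D and compounds 21–23 are written as single tautomers of enolised acyl‑triones.

## Analysis of the target

The target is a tetracycle. A gem‑dimethylcyclobutane (ring A: C1, C9, C10, C11) is trans‑fused to a nine‑membered carbocycle (ring B: C1–C9) with an exocyclic methylidene at C8. A dihydropyran (ring C: O, C4, C5, C1', C2', C3') is fused to ring B across C4–C5 and to an enolised isobutyryl‑cyclohexanetrione (ring D) across C2'–C3'.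

There are four stereocentres: C1 (R) and C9 (S) at the trans A/B fusion, the quaternary C4 (S) bearing O and CH3, and C5 (R), whose hydrogen is anti to the C4 methyl (trans B/C fusion). The two vicinal pairs are separated by C2–C3 on one side and C6–C8 on the other, so their mutual relationship is remote.

Sensitive groups are the 1,1‑disubstituted alkene (acid‑induced migration or transannular capture), the tertiary alkyl enol ether at C4 (ionisation) and the acidic, chelating β‑triketone. The triketone would not survive organometallic reagents, ylides or irradiation, so ring D has to enter last.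

The difficulties are the nine‑membered ring, the strained trans‑fused cyclobutane, the remote stereorelationship and the quaternary C4–O centre.

The strategy rests on the substitution pattern of ring A. The CH2 (C10) sits on C9, next to C8, and the CMe2 (C11) sits on C1. With C8 as a ketone, C9=C1 is an enone double bond and ring A is the head‑to‑tail [2+2] adduct of that enone with isobutylene. The same ketone makes C9 epimerisable and later becomes the methylidene group.

## Retrosynthetic reasoning

**24 ⇒ 23 (O–C3').** Ring C is opened at the enol‑ether bond O–C3', not at O–C4. The oxygen then stays on C4, and the forward closure is a loss of water between the C4 hydroxyl and the C3' carbonyl of 23. The C4–O bond is never broken, so the quaternary centre cannot be scrambled; a cut at O–C4 would call for a C4 cation. The forward step must pick C3' over C7'. C7' is held in the chelated enol of the acyl‑triketone, while C3' is the one isolated ketone.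

**23 ⇒ 19 + 21 (C1'–C2').** This cut gives a β‑hydroxy aldehyde 19 and the trione 21, whose C2' is its most nucleophilic carbon. The forward reaction is condensation followed by conjugate hydride transfer. This avoids O‑alkylation and an SN2 reaction at a β‑branched carbon, and it brings ring D in at the very end.

**21 ⇒ 20 (two C–CH3 bonds).** The trione is the dearomatised, geminally C‑methylated form of the acylphloroglucinol 20.

**19 ⇒ 18 ⇒ 17 ⇒ 16 (oxidation level, C8=CH2).** The aldehyde comes from the primary alcohol of diol 18, the diol from acetonide 17, and the methylidene group from ketone 16. Methylenation has to precede acetonide removal, because a free C4 hydroxyl would add across the ring to a C8 ketone.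

**16 ⇒ 13 + 14 (C9–C10 and C1–C11).** Both bonds of ring A that do not belong to ring B are cut, which gives the Z‑cyclononenone 13 and isobutylene 14. No other cut removes ring A in one step and leaves a carbonyl exactly where the methylidene group is needed. The forward reaction must give the head‑to‑tail adduct, add to the correct face of C1 relative to C4/C5, and end with the trans fusion; the last is secured by epimerisation at C9. Ring C is kept as an acetonide so that the enone is the only chromophore and ring B is conformationally biased.

**13 ⇒ 12 ⇒ 11 ⇒ 10 (C9=C1, then C8–C9).** The ring alkene is cut by ring‑closing metathesis to dienone 12, whose vinyl ketone comes from aldehyde 10 by vinyl addition (11) and oxidation. Closing ring B at the only double bond it contains keeps C4 and C5 away from the ring‑forming event.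

**10 ⇒ 9 ⇒ 8 ⇒ 7 ⇒ 4 + 5 (C5–C6).** The C6–C8 arm is cut from C5, which leads to epoxy alcohol 4 and the organomagnesium reagent 6 made from bromide 5. Attack at C5 with inversion, together with the E geometry of the epoxide, gives the trans relationship of C4‑CH3 and C5‑H. An acetal‑masked aldehyde at C8 would save a step, but no acid cleaves such an acetal and spares the acetonide, so C8 comes in as a silyl ether and is oxidised after fluoride deprotection.

**4 ⇒ 3 ⇒ 2 ⇒ 1.** The epoxide comes from tartrate‑controlled epoxidation of the E allylic alcohol 3, which is the reduced form of the enoate 2 from a two‑carbon phosphonate olefination of ketone 1. The epoxidation is the single source of absolute configuration.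

## Alternatives that were turned down

**Alternative 1:** Ring B is cut at C4–C5, an aldol‑type bond. The precursor is A2, a trans‑1,2‑disubstituted gem‑dimethylcyclobutane with a methyl ketone arm (C2–C4) on C1 and, on C9, the C8‑methylidene chain ending in an α‑bromo ester at C5. In the forward step a divalent samarium reductant under high dilution makes a trivalent samarium enolate that adds to the ketone and gives the β‑hydroxy ester A1.
- For: this Reformatsky‑type closure is one of the more dependable C–C closures of eight‑ and nine‑membered rings, because the metal templates both ends. The cyclobutane and its trans relationship are settled beforehand on a small ring, so no medium‑ring photochemistry is needed. On that point it is stronger than the chosen plan. A1 already carries the methylidene group and C1' at the ester level.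
- Against: C4 and C5 are both created in the ring‑closing event, under the control of a chelate and of the distant C1/C9 only, with four diastereomers possible. An enantiopure cyclobutane with two differentiated arms costs a long linear sequence. A1 is prone to retro‑aldol opening.
- Comparison: alternative 1 secures C1/C9 and leaves C4/C5 uncertain; the chosen plan does the reverse. It was preferred because C4/C5 are set by a reagent‑controlled reaction on an acyclic compound, and the whole risk sits in one step that is reached quickly.

**Alternative 2:** Both heteroatom‑side bonds of ring C (C1'–C2' and O–C4) are cut at once, which gives the enal A4 (C8 ketone, C4=C5 ring alkene with trans ring bonds, CHO on C5) and trione 21. In the forward step an amine‑salt‑catalysed Knoevenagel condensation gives a 1‑oxatriene that closes by 6π electrocyclisation to the 2H‑pyran A3.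
- For: it is the most convergent end game; ring C is built and ring D attached in one operation by a well‑known formal [3+3] reaction. In step count at the end it is superior.
- Against: C4 arises in a reversible electrocyclisation, so its configuration depends on torquoselectivity under the remote C1/C9 centres and can drift. A3 still has a C5=C1' double bond that must be reduced with hydrogen delivered anti to the C4 methyl, next to an enolised triketone. C8 is still a ketone and would have to be methylenated in the presence of the acidic ring D. A4 itself needs a trans‑configured trisubstituted alkene in a nine‑membered ring.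
- Comparison: the chosen plan is longer at the end, but C4 carries its oxygen from an epoxide onward and C5 is fixed before ring B exists, so neither can drift.

**Alternative 3:** Ring B is cut at C5–C6 and reconnected at C3–C8, so that it arises by four‑carbon expansion of a cyclopentane. In the forward step the potassium alkoxide of the 1,2‑dialkenyl carbinol A6 undergoes an anionic oxy‑Cope shift; protonation and base equilibration at C9 give the trans‑fused cyclononenone A5.
- For: the isobutylene photocycloaddition is done on a five‑membered enone, where it has firm precedent, and the nine‑membered ring comes from a sigmatropic shift and not from a cyclisation. Both steps are better precedented than their counterparts in the chosen plan.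
- Against: A5 has a C3=C4 alkene and no oxygen at C4, so the quaternary C4–O centre must still be installed regio‑ and stereoselectively on a medium‑ring alkene. C5 depends on the chair/boat preference of the rearrangement and on a trans arrangement of the two alkenyl groups in A6, which is not the one a convex‑face addition gives. The photoadduct is racemic unless resolved.
- Comparison: alternative 3 wins on precedent. The chosen plan has C4–O and C5 in place with absolute control from the third step and needs fewer steps after the ring is formed.

Key step: step 11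

## Route

Step 1
Reactants: 1 hex-5-en-2-one
Product: 2 ethyl (2E)-3-methylhepta-2,6-dienoate
Conditions: (EtO)2P(O)CH2CO2Et, NaH, THF, 0 °C to rt; minor Z ester removed by chromatography
Reagents that add atoms: triethyl phosphonoacetate, CCOC(=O)CP(=O)(OCC)OCC
Why: Horner–Wadsworth–Emmons olefination of the methyl ketone; the stabilised phosphonate anion should give the E trisubstituted enoate as the main isomer, and the Z ester is removed here so that a single epoxide series is carried on.

Step 2
Reactants: 2 ethyl (2E)-3-methylhepta-2,6-dienoate
Product: 3 (2E)-3-methylhepta-2,6-dien-1-ol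
Conditions: iBu2AlH (2.2 equiv), CH2Cl2, −78 to 0 °C; aq. potassium sodium tartrate
Reagents that add atoms: none
Why: 1,2-Reduction of the conjugated ester by iBu2AlH at low temperature gives the allylic alcohol and leaves both alkenes untouched.

Step 3
Reactants: 3 (2E)-3-methylhepta-2,6-dien-1-ol
Product: 4 [(2S,3S)-3-(but-3-en-1-yl)-3-methyloxiran-2-yl]methanol
Conditions: Ti(OiPr)4 (cat.), L-(+)-diethyl tartrate (cat.), tBuOOH, 4 Å MS, CH2Cl2, −20 °C
Reagents that add atoms: tert-butyl hydroperoxide, CC(C)(C)OO
Why: Sharpless asymmetric epoxidation; with L-(+)-diethyl tartrate an (E)-3-methylalk-2-en-1-ol is epoxidised on the face that gives the (2S,3S) epoxide, which sets C4 directly and prepares C5 for inversion; the isolated terminal alkene does not react.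

Step 4
Reactants: 4 [(2S,3S)-3-(but-3-en-1-yl)-3-methyloxiran-2-yl]methanol; 5 (3-bromopropoxy)(tert-butyl)dimethylsilane
Product: 7 (2R,3S)-2-[3-(tert-butyldimethylsilyloxy)propyl]-3-methylhept-6-ene-1,3-diol, via Grignard reagent 6 (not isolated)
Conditions: 5, Mg, THF, rt; then CuI (10 mol %), 4, THF, −30 to 0 °C (3 equiv of 6); aq. NH4Cl
Reagents that add atoms: none
Why: Copper-catalysed Grignard opening of a 2,3-epoxy alcohol; the fully substituted C4 terminus is closed to SN2 attack, so the organocopper species should attack C5 with inversion and give the 1,3-diol with C4 (S) and C5 (R); one equivalent of 6 is spent on the hydroxyl group.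

Step 5
Reactants: 7 (2R,3S)-2-[3-(tert-butyldimethylsilyloxy)propyl]-3-methylhept-6-ene-1,3-diol
Product: 8 tert-butyl{3-[(4S,5R)-4-(but-3-en-1-yl)-2,2,4-trimethyl-1,3-dioxan-5-yl]propoxy}dimethylsilane
Conditions: Me2C(OMe)2, PPTS (cat.), CH2Cl2, rt
Reagents that add atoms: 2,2-dimethoxypropane, COC(C)(C)OC
Why: Acid-catalysed transketalisation turns the 1,3-diol into the six-membered acetonide, which masks both oxygens of ring C and holds the C3 and C6 chains trans-diequatorial; the primary silyl ether tolerates PPTS.

Step 6
Reactants: 8 tert-butyl{3-[(4S,5R)-4-(but-3-en-1-yl)-2,2,4-trimethyl-1,3-dioxan-5-yl]propoxy}dimethylsilane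
Product: 9 3-[(4S,5R)-4-(but-3-en-1-yl)-2,2,4-trimethyl-1,3-dioxan-5-yl]propan-1-ol
Conditions: Bu4NF, THF, 0 °C to rt
Reagents that add atoms: none
Why: Fluoride cleaves the silyl ether and leaves the acetonide alone; this orthogonality is the reason the C8 terminus is carried as a silyl ether.

Step 7
Reactants: 9 3-[(4S,5R)-4-(but-3-en-1-yl)-2,2,4-trimethyl-1,3-dioxan-5-yl]propan-1-ol
Product: 10 3-[(4S,5R)-4-(but-3-en-1-yl)-2,2,4-trimethyl-1,3-dioxan-5-yl]propanal
Conditions: Dess–Martin periodinane, NaHCO3, CH2Cl2, 0 °C to rt
Reagents that add atoms: none
Why: Dess–Martin oxidation under bicarbonate buffer gives the C8 aldehyde without acid that would open the acetonide.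

Step 8
Reactants: 10 3-[(4S,5R)-4-(but-3-en-1-yl)-2,2,4-trimethyl-1,3-dioxan-5-yl]propanal
Product: 11 5-[(4S,5R)-4-(but-3-en-1-yl)-2,2,4-trimethyl-1,3-dioxan-5-yl]pent-1-en-3-ol (both carbinol epimers)
Conditions: CH2=CHMgBr, THF, −78 °C
Reagents that add atoms: vinylmagnesium bromide, C=C[Mg]Br
Why: Grignard 1,2-addition forms C8–C9; the new carbinol centre is not controlled and need not be, because it is oxidised in the next step.

Step 9
Reactants: 11 5-[(4S,5R)-4-(but-3-en-1-yl)-2,2,4-trimethyl-1,3-dioxan-5-yl]pent-1-en-3-ol
Product: 12 5-[(4S,5R)-4-(but-3-en-1-yl)-2,2,4-trimethyl-1,3-dioxan-5-yl]pent-1-en-3-one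
Conditions: Dess–Martin periodinane, NaHCO3, CH2Cl2, 0 °C
Reagents that add atoms: none
Why: Dess–Martin oxidation of the allylic alcohol gives the vinyl ketone, which is used at once because it is prone to polymerisation and conjugate addition.

Step 10
Reactants: 12 5-[(4S,5R)-4-(but-3-en-1-yl)-2,2,4-trimethyl-1,3-dioxan-5-yl]pent-1-en-3-one
Product: 13 (4S,5R)-Z-cyclononenone acetonide (ring B with C8 ketone and Z C9=C1 alkene; 2,2-dimethyl-1,3-dioxane trans-fused across C4 and C5; CH3 on C4)
Conditions: second-generation Hoveyda–Grubbs catalyst RuCl2(H2IMes)(=CH–C6H4-2-OiPr) (10 mol %), toluene (1 mM), 80 °C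
Reagents that add atoms: none
Why: Ring-closing metathesis; the catalyst should load at the unhindered butenyl alkene and close onto the vinyl ketone under high dilution, the trans-diequatorial dioxane holds the two chains gauche and near each other, and a conjugated nine-membered enone is expected to accept only the Z double bond.

Step 11
Reactants: 13 (4S,5R)-Z-cyclononenone acetonide; 14 isobutylene
Product: 16 (1R,4S,5R,9S)-trans-fused 11,11-dimethylbicyclo[7.2.0]undecan-8-one acetonide, via cis-fused photoadduct 15 (not isolated)
Conditions: hν (350 nm, borosilicate filter), 14 (large excess, condensed), CH2Cl2, −40 °C; then NaOMe, MeOH, rt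
Reagents that add atoms: none
Why: Excitation of the enone near 350 nm and intersystem crossing give a triplet that relaxes by twisting about C9=C1 (in a nine-membered ring partly as far as the strained E enone), and this species adds isobutylene stepwise through a triplet 1,4-biradical that closes after spin inversion. The closest known reaction type is the head-to-tail [2+2] photocycloaddition of cyclic enones with isobutylene. Ring A is closed as a four-membered ring by intermolecular [2+2] cycloaddition, the bonds C9–C10 and C1–C11 forming one after the other and the second by collapse of the biradical. The orientation needed, CH2 on the α carbon C9 and CMe2 on the β carbon C1, is the normal one for an electron-rich 1,1-disubstituted alkene. C1 is set by the face of the twisted alkene that isobutylene reaches: the trans-fused dioxane fixes the C3–C4–C5–C6 segment so that one face of C9=C1 is turned toward the ring interior and addition is expected on the outer face, which is substrate control across several bonds and the weakest element of the plan. C9 is not set kinetically; NaOMe epimerises it through the C8 enolate to the trans fusion, which is expected to be the more stable one in a bicyclo[7.2.0]undecanone. The enone is the only chromophore at this wavelength, which is why ring D is not yet present.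

Step 12
Reactants: 16 (1R,4S,5R,9S)-trans-fused 11,11-dimethylbicyclo[7.2.0]undecan-8-one acetonide
Product: 17 (1R,4S,5R,9S)-8-methylidene acetonide (acetonide of diol 18)
Conditions: Ph3PCH3Br, KOtBu, toluene, rt to 80 °C
Reagents that add atoms: methyltriphenylphosphonium bromide, C[P+](c1ccccc1)(c1ccccc1)c1ccccc1.[Br-]
Why: Wittig methylenation of the C8 ketone; the ylide is basic, but C9 already has its thermodynamically preferred trans configuration, and the ketone is converted before the diol is freed because C4–OH would otherwise add across the ring to C8.

Step 13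
Reactants: 17 (1R,4S,5R,9S)-8-methylidene acetonide
Product: 18 (1R,4S,5R,9S)-5-(hydroxymethyl)-4,11,11-trimethyl-8-methylidenebicyclo[7.2.0]undecan-4-ol
Conditions: PPTS (cat.), MeOH, rt
Reagents that add atoms: none
Why: Mild acid-catalysed exchange with methanol removes the acetonide; PPTS is weak enough to leave the 1,1-disubstituted alkene and the tertiary alcohol alone.

Step 14
Reactants: 18 (1R,4S,5R,9S)-5-(hydroxymethyl)-4,11,11-trimethyl-8-methylidenebicyclo[7.2.0]undecan-4-ol
Product: 19 (1R,4S,5S,9S)-4-hydroxy-4,11,11-trimethyl-8-methylidenebicyclo[7.2.0]undecane-5-carbaldehyde (same geometry at C5; the descriptor changes by priority only)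
Conditions: TEMPO (cat.), PhI(OAc)2, CH2Cl2, rt
Reagents that add atoms: none
Why: Oxoammonium (TEMPO) oxidation is selective for the primary alcohol and the tertiary C4–OH cannot be oxidised; the β-hydroxy aldehyde is used crude and at once because it can epimerise at C5, dehydrate or cleave by retro-aldol reaction.

Step 15
Reactants: 20 phlorisobutyrophenone
Product: 21 3,5-dihydroxy-6,6-dimethyl-2-(2-methylpropanoyl)cyclohexa-2,4-dien-1-one (enol form of 2-isobutyryl-4,4-dimethylcyclohexane-1,3,5-trione)
Conditions: MeI (2.2 equiv), NaOMe, MeOH, 0 °C to rt
Reagents that add atoms: iodomethane, CI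
Why: Dearomatising C-methylation of an acylphloroglucinol; the second methyl group enters at the same ring carbon and fixes the trione, which is separated from ring-methylated aromatic and over-methylated by-products.

Step 16
Reactants: 19 (1R,4S,5S,9S)-4-hydroxy-4,11,11-trimethyl-8-methylidenebicyclo[7.2.0]undecane-5-carbaldehyde; 21 3,5-dihydroxy-6,6-dimethyl-2-(2-methylpropanoyl)cyclohexa-2,4-dien-1-one
Product: 23 (1R,4S,5R,9S)-C1'-linked trione alcohol (C5–CH2–C2' of ring D; free C4–OH), via alkylidene trione 22 (not isolated)
Conditions: diethyl 2,6-dimethyl-1,4-dihydropyridine-3,5-dicarboxylate (Hantzsch ester), L-proline (20 mol %), CH2Cl2, rt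
Reagents that add atoms: none
Why: Organocatalytic reductive alkylation: amine-catalysed Knoevenagel condensation at C2' gives the alkylidene trione 22, which is reduced at once by conjugate hydride transfer from the Hantzsch ester; C1'–C2' forms under nearly neutral conditions that suit the β-hydroxy aldehyde, and the isolated methylidene group is not reduced.

Step 17
Reactants: 23 (1R,4S,5R,9S)-C1'-linked trione alcohol
Product: 24 target CNP0497637.1
Conditions: PPTS (cat.), 4 Å MS, toluene, 60 °C
Reagents that add atoms: none
Why: Acid-catalysed hemiketalisation of the C4 hydroxyl onto the C3' carbonyl and loss of water give the vinylogous ester and close the six-membered ring C with the C4–O bond intact, so C4 keeps its configuration; C3' should be preferred because C7' is held in the chelated enol of the acyl-triketone, and PPTS is too weak to ionise the tertiary alcohol.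

## Compound list

1 | hex-5-en-2-one | C=CCCC(C)=O | starting material
2 | ethyl (2E)-3-methylhepta-2,6-dienoate | CCOC(=O)/C=C(\C)CCC=C | intermediate
3 | (2E)-3-methylhepta-2,6-dien-1-ol | OC/C=C(\C)CCC=C | intermediate
4 | [(2S,3S)-3-(but-3-en-1-yl)-3-methyloxiran-2-yl]methanol | OC[C@@H]1O[C@@]1(C)CCC=C | intermediate
5 | (3-bromopropoxy)(tert-butyl)dimethylsilane | BrCCCO[Si](C)(C)C(C)(C)C | starting material
6 | [3-(tert-butyldimethylsilyloxy)propyl]magnesium bromide | CC(C)(C)[Si](C)(C)OCCC[Mg]Br | intermediate
7 | (2R,3S)-2-[3-(tert-butyldimethylsilyloxy)propyl]-3-methylhept-6-ene-1,3-diol | CC(C)(C)[Si](C)(C)OCCC[C@H](CO)[C@@](C)(O)CCC=C | intermediate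
8 | tert-butyl{3-[(4S,5R)-4-(but-3-en-1-yl)-2,2,4-trimethyl-1,3-dioxan-5-yl]propoxy}dimethylsilane | CC(C)(C)[Si](C)(C)OCCC[C@@H]1COC(C)(C)O[C@@]1(C)CCC=C | intermediate
9 | 3-[(4S,5R)-4-(but-3-en-1-yl)-2,2,4-trimethyl-1,3-dioxan-5-yl]propan-1-ol | OCCC[C@@H]1COC(C)(C)O[C@@]1(C)CCC=C | intermediate
10 | 3-[(4S,5R)-4-(but-3-en-1-yl)-2,2,4-trimethyl-1,3-dioxan-5-yl]propanal | O=CCC[C@@H]1COC(C)(C)O[C@@]1(C)CCC=C | intermediate
11 | 5-[(4S,5R)-4-(but-3-en-1-yl)-2,2,4-trimethyl-1,3-dioxan-5-yl]pent-1-en-3-ol (both carbinol epimers) | C=CC(O)CC[C@@H]1COC(C)(C)O[C@@]1(C)CCC=C | intermediate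
12 | 5-[(4S,5R)-4-(but-3-en-1-yl)-2,2,4-trimethyl-1,3-dioxan-5-yl]pent-1-en-3-one | C=CC(=O)CC[C@@H]1COC(C)(C)O[C@@]1(C)CCC=C | intermediate
13 | (4S,5R)-Z-cyclononenone acetonide (C8 ketone, Z C9=C1, trans-fused 2,2-dimethyl-1,3-dioxane across C4/C5, CH3 on C4) | C1C[C@@H]2COC(C)(C)O[C@@]2(C)CC/C=C\C1=O | intermediate
14 | isobutylene (2-methylpropene) | C=C(C)C | starting material
15 | (1R,4S,5R,9R)-cis-fused 11,11-dimethylbicyclo[7.2.0]undecan-8-one acetonide | O=C1CC[C@@H]2COC(C)(C)O[C@@]2(C)CC[C@@H]2[C@H]1CC2(C)C | intermediate
16 | (1R,4S,5R,9S)-trans-fused 11,11-dimethylbicyclo[7.2.0]undecan-8-one acetonide | O=C1CC[C@@H]2COC(C)(C)O[C@@]2(C)CC[C@@H]2[C@@H]1CC2(C)C | intermediate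
17 | (1R,4S,5R,9S)-8-methylidene acetonide (acetonide of 18) | C=C1CC[C@@H]2COC(C)(C)O[C@@]2(C)CC[C@@H]2[C@@H]1CC2(C)C | intermediate
18 | (1R,4S,5R,9S)-5-(hydroxymethyl)-4,11,11-trimethyl-8-methylidenebicyclo[7.2.0]undecan-4-ol | C=C1CC[C@H](CO)[C@@](C)(O)CC[C@@H]2[C@@H]1CC2(C)C | intermediate
19 | (1R,4S,5S,9S)-4-hydroxy-4,11,11-trimethyl-8-methylidenebicyclo[7.2.0]undecane-5-carbaldehyde | C=C1CC[C@H](C=O)[C@@](C)(O)CC[C@@H]2[C@@H]1CC2(C)C | intermediate
20 | phlorisobutyrophenone (2-methyl-1-(2,4,6-trihydroxyphenyl)propan-1-one) | CC(C)C(=O)c1c(O)cc(O)cc1O | starting material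
21 | 3,5-dihydroxy-6,6-dimethyl-2-(2-methylpropanoyl)cyclohexa-2,4-dien-1-one | CC(C)C(=O)C1=C(O)C=C(O)C(C)(C)C1=O | intermediate
22 | (1R,4S,5R,9S)-alkylidene trione (Knoevenagel adduct, C1'=C2', alkene geometry open) | C=C1CC[C@H](C=C3C(=O)C(C)(C)C(=O)C(C(=O)C(C)C)=C3O)[C@@](C)(O)CC[C@@H]2[C@@H]1CC2(C)C | intermediate
23 | (1R,4S,5R,9S)-C1'-linked trione alcohol | C=C1CC[C@H](CC3=C(O)C(C)(C)C(=O)C(C(=O)C(C)C)=C3O)[C@@](C)(O)CC[C@@H]2[C@@H]1CC2(C)C | intermediate
24 | CNP0497637.1, (1R,4S,5R,9S) | C=C1CC[C@@H]2CC3=C(O[C@@]2(C)CC[C@@H]2[C@@H]1CC2(C)C)C(C)(C)C(=O)C(C(=O)C(C)C)=C3O | target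

## Step count and least certain steps

Total step count: 17. Longest linear sequence: 16 (steps 1–14, 16 and 17); step 15 is a one-step side branch.

**Step 11 (key step).** Several processes can divert the excited nine-membered enone.
- Energy can be lost in Z/E isomerisation without addition.
- γ-Hydrogen transfer can deconjugate the enone.
- The biradical can close in the head-to-head sense.
- Isobutylene can add to both faces of C9=C1, because the only bias is the conformation imposed by the distant dioxane. The C1 epimer series would then have to be separated after the base treatment.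

Fallback: the cyclobutane is made thermally on a ring-closed allylic ether instead of photochemically on the enone. It sets out from 11 and returns at 15, and through the base treatment of step 11 at 16.
- Silylation of 11 (TBSCl, imidazole) gives the diene silyl ether F1.
- Ring-closing metathesis with the same ruthenium catalyst gives the Z-cyclononenyl silyl ether F2.
- The keteniminium ion generated from N,N-dimethylisobutyramide (Tf2O, 2,4,6-collidine) adds to the Z alkene. Its electrophilic carbon should bond to C9, so that positive charge develops at C1, away from the C8 oxygen. Hydrolysis then gives the cis-fused cyclobutanone F3 with C=O at C10 and CMe2 at C11.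
- Wolff–Kishner reduction (N2H4·H2O, KOH, diethylene glycol, 200 °C) removes the C10 carbonyl and is expected to cleave the silyl ether as well, giving the alcohol F4.
- Dess–Martin oxidation gives 15.

Facial selectivity stays substrate-controlled in this sequence too.

**Step 10.** Intermolecular metathesis (oligomer formation) can outrun closure of the strained nine-membered ring, and the electron-poor vinyl ketone is a slow partner that can also chelate ruthenium.

Fallback: the ring is closed at the alcohol oxidation level. It sets out from 11 and returns at 13. Metathesis of the free allylic alcohol 11 gives the Z-cyclononenol F5, and Dess–Martin or MnO2 oxidation gives 13.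

**Step 4.** Regiocontrol can be lost: the magnesium alkoxide of 4 can undergo Payne rearrangement and then be opened at C1', or magnesium halide can open the epoxide to a halohydrin before the copper reagent attacks C5.

Fallback: C5 is activated electronically as the α carbon of a glycidic ester. It sets out from 4 and returns at 7.
- TEMPO/PhI(OAc)2 in MeCN–H2O oxidises 4 to the epoxy acid F6.
- Me3SiCHN2 gives the methyl ester F7.
- The cuprate made from 6 and CuBr·SMe2 opens F7 at the α carbon with inversion to the β-hydroxy ester F8.
- LiAlH4 reduces F8 to 7.

**Step 16.** Under amine catalysis the β-hydroxy aldehyde 19 can cleave by retro-aldol reaction (which opens ring B), lose water to the enal, or epimerise at C5 before the slow condensation of an α-branched aldehyde takes place.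

Fallback: the tertiary hydroxyl is capped so that no alkoxide can form. It sets out from 18 and returns at 23.
- Et3SiOTf/2,6-lutidine gives the bis(triethylsilyl) ether F9.
- Swern conditions ((COCl)2, DMSO, then Et3N) oxidise the primary silyl ether directly to the silyloxy aldehyde F10.
- Reductive coupling with 21 as in step 16 gives the silyl-protected coupling product F11.
- PPTS/MeOH removes the silyl group to give 23, which closes to 24 under the conditions of step 17.

## Further compounds

F1 | step 11 | tert-butyldimethylsilyl ether of 11 | C=CC(O[Si](C)(C)C(C)(C)C)CC[C@@H]1COC(C)(C)O[C@@]1(C)CCC=C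
F2 | step 11 | (4S,5R)-Z-cyclononenyl tert-butyldimethylsilyl ether acetonide (C8–OSi, Z C9=C1) | C1C[C@@H]2COC(C)(C)O[C@@]2(C)CC/C=C\C1O[Si](C)(C)C(C)(C)C
F3 | step 11 | (1R,4S,5R,9R)-cis-fused 11,11-dimethyl-10-oxo-8-silyloxybicyclo[7.2.0]undecane acetonide | C1C[C@@H]2COC(C)(C)O[C@@]2(C)CC[C@@H]3[C@@H](C(=O)C3(C)C)C1O[Si](C)(C)C(C)(C)C
F4 | step 11 | (1R,4S,5R,9R)-cis-fused 11,11-dimethylbicyclo[7.2.0]undecan-8-ol acetonide | C1C[C@@H]2COC(C)(C)O[C@@]2(C)CC[C@@H]3[C@@H](CC3(C)C)C1O
F5 | step 10 | (4S,5R)-Z-cyclononenol acetonide (C8–OH, Z C9=C1) | C1C[C@@H]2COC(C)(C)O[C@@]2(C)CC/C=C\C1O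
F6 | step 4 | (2R,3S)-3-(but-3-en-1-yl)-3-methyloxirane-2-carboxylic acid | OC(=O)[C@@H]1O[C@@]1(C)CCC=C
F7 | step 4 | methyl (2R,3S)-3-(but-3-en-1-yl)-3-methyloxirane-2-carboxylate | COC(=O)[C@@H]1O[C@@]1(C)CCC=C
F8 | step 4 | methyl (2S,3S)-2-[3-(tert-butyldimethylsilyloxy)propyl]-3-hydroxy-3-methylhept-6-enoate | CC(C)(C)[Si](C)(C)OCCC[C@H](C(=O)OC)[C@@](C)(O)CCC=C
F9 | step 16 | bis(triethylsilyl) ether of 18 | C=C1CC[C@H](CO[Si](CC)(CC)CC)[C@@](C)(O[Si](CC)(CC)CC)CC[C@@H]2[C@@H]1CC2(C)C
F10 | step 16 | 4-O-triethylsilyl ether of 19 | C=C1CC[C@H](C=O)[C@@](C)(O[Si](CC)(CC)CC)CC[C@@H]2[C@@H]1CC2(C)C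
F11 | step 16 | 4-O-triethylsilyl ether of 23 | C=C1CC[C@H](CC3=C(O)C(C)(C)C(=O)C(C(=O)C(C)C)=C3O)[C@@](C)(O[Si](CC)(CC)CC)CC[C@@H]2[C@@H]1CC2(C)C
A1 | alternative 1 | bicyclic β-hydroxy ester with ring B closed at C4–C5 | C=C1CC[C@H](C(=O)OC)[C@@](C)(O)CC[C@@H]2[C@@H]1CC2(C)C
A2 | alternative 1 | open-chain cyclobutane bearing the methyl ketone arm and the α-bromo ester arm | CC(=O)CC[C@@H]1[C@@H](C(=C)CCC(Br)C(=O)OC)CC1(C)C
A3 | alternative 2 | tetracyclic 2H-pyran with C5=C1' double bond and C8 ketone | O=C1CCC2=CC3=C(O[C@@]2(C)CC[C@@H]2[C@@H]1CC2(C)C)C(C)(C)C(=O)C(C(=O)C(C)C)=C3O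
A4 | alternative 2 | (1R,9S)-norcaryophyllene enal (C8 ketone, C4=C5 with trans ring bonds, CHO on C5) | O=C1CC/C(C=O)=C(C)/CC[C@@H]2[C@@H]1CC2(C)C
A5 | alternative 3 | trans-fused cyclononenone with C3=C4 alkene and C1' silyl ether | O=C1CC[C@H](CO[Si](C)(C)C(C)(C)C)/C(C)=C/C[C@@H]2[C@@H]1CC2(C)C
A6 | alternative 3 | trans-1,2-dialkenyl 6,6-dimethylbicyclo[3.2.0]heptan-2-ol | C=C[C@@]1(O)[C@H](/C(C)=C/CO[Si](C)(C)C(C)(C)C)C[C@@H]2[C@H]1CC2(C)C
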